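**Retrosynthetic overview**

1. The pendant 4-hydroxy-2-pyranone is cut back to a C3 carboxylic acid plus a four-carbon acetoacetate unit (acylation of a bis-silyl dienol ether, then lactonisation). The styryl arm is cut at its alkene to a 6-methyl group and 4-hydroxybenzaldehyde.
2. Key disconnection: the dihydrofuran ring O1–C2–C3–C3a–C7a. C3 carries both the bond to the pyranone carbon C3a and one exocyclic carbon. These three atoms map onto C3, C4a and the ketone carbon C4 of a six-membered 2-aryl-2,3-dihydropyran-4-one fused to the same edge of the same 2-pyranone. A 1,2-shift of the ring-fusion carbon from C4 to C3 therefore makes C3–C3a and pushes C4 out as the carboxyl carbon.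
3. The (S)-2-aryl-dihydropyranone comes from an enantioselective oxa-Michael closure of the 3-cinnamoyl-4-hydroxy-2-pyranone obtained from dehydroacetic acid and 3,4-diacetoxybenzaldehyde.
4. Ring order: fused 2-pyranone (present in dehydroacetic acid), then dihydropyran-4-one (step 3), contracted to the trans dihydrofuran (step 4), then the pendant 2-pyranone (step 13). C2 is set in step 3; C3 is set in step 4 under control of C2.

Key step: step 4

Assumption: the sense of induction in step 3 cannot be predicted with certainty. The squaramide pseudo-enantiomer used is the one that gives (S)-5. Enolisable 1,3-dicarbonyl compounds are drawn as one tautomer.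

**Route**

Step 1
Reactants: 1 3,4-dihydroxybenzaldehyde
Product: 2 3,4-diacetoxybenzaldehyde
Conditions: Ac2O (2.5 equiv), pyridine, DMAP (cat.), CH2Cl2, 0 °C to rt
Reagents that add atoms: acetic anhydride, CC(=O)OC(C)=O
Why: Standard O-acylation of both phenols; the acetates are electron-withdrawing and acid-stable, which is what the aryl ring needs in step 4.

Step 2
Reactants: 2 3,4-diacetoxybenzaldehyde; 3 dehydroacetic acid
Product: 4 3-[(2E)-3-(3,4-diacetoxyphenyl)prop-2-enoyl]-4-hydroxy-6-methyl-2H-pyran-2-one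
Conditions: piperidine (10 mol%), CHCl3, reflux, azeotropic removal of water
Reagents that add atoms: none
Why: Amine-catalysed aldol condensation (Claisen–Schmidt/Knoevenagel type) at the acetyl methyl group of 3; the acidic pyranone (pKa about 5) holds piperidine as its salt, which should spare the aryl acetates, and dehydration gives the conjugated E enone.

Step 3
Reactants: 4 3-[(2E)-3-(3,4-diacetoxyphenyl)prop-2-enoyl]-4-hydroxy-6-methyl-2H-pyran-2-one
Product: 5 (S)-2-(3,4-diacetoxyphenyl)-7-methyl-2,3-dihydro-4H,5H-pyrano[3,2-c]pyran-4,5-dione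
Conditions: N-[3,5-bis(trifluoromethyl)phenyl]squaramide of 9-amino-9-deoxy-epi-quinine or 9-amino-9-deoxy-epi-quinidine (10 mol%, pseudo-enantiomer selected for the drawn configuration), toluene, −20 °C; filtration through silica, recrystallisation
Reagents that add atoms: none
Why: Enantioselective intramolecular oxa-Michael addition (6-endo-trig), the reaction type used to close 2'-hydroxychalcones to flavanones: the quinuclidine deprotonates the vinylogous acid, the squaramide binds the ketone/lactone 1,3-dicarbonyl, and the chiral ion pair delivers oxygen to one enone face to set C2 as S; low temperature and removal of the base before concentration should limit retro-oxa-Michael erosion.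

Step 4
Reactants: 5 (S)-2-(3,4-diacetoxyphenyl)-7-methyl-2,3-dihydro-4H,5H-pyrano[3,2-c]pyran-4,5-dione
Product: 8 methyl (2S,3S)-2-(3,4-diacetoxyphenyl)-6-methyl-4-oxo-2,3-dihydro-4H-furo[3,2-c]pyran-3-carboxylate, via 4-methoxy enol ether 6 (not isolated), via trans 3-iodanyl 4,4-dimethyl ketal 7 (not isolated)
Conditions: PhI(OAc)2 (1.2 equiv), conc. H2SO4 (cat.), HC(OMe)3, 0 °C to rt
Reagents that add atoms: trimethyl orthoformate, COC(OC)OC
Why: Acid and orthoformate turn the C4 ketone into the methyl enol ether 6, whose C3 attacks trivalent iodine while methanol adds at C4 to give the ketal iodane 7; the ring-fusion carbon C4a (the future C3a) then shifts from C4 to C3 as iodobenzene leaves, and the dimethoxycarbenium ion collapses to the exocyclic methyl ester. The closest known reaction is the oxidative ring contraction of flavanones by trivalent iodine (or trivalent thallium) in trimethyl orthoformate to trans methyl 2-aryl-2,3-dihydrobenzofuran-3-carboxylates, here with the oxygen-bearing pyranone carbon in the role of the migrating arene carbon. The dihydrofuran ring O1–C2–C3–C3a–C7a is thus closed by a 1,2-shift through a three-membered bridged transition state and not by a cyclisation; C2 and its C–O bond are untouched, so the S configuration from step 3 is carried over. The new stereocentre C3 is controlled by C2: only the iodane with an equatorial C3–I bond, trans to the equatorial C2 aryl group, has C–I antiperiplanar to the migrating C4–C4a ring bond, and migration with inversion at C3 places the ester carbon anti to the aryl group (2S,3S), which is also the thermodynamic epimer. The step needs migration of C4a in preference to a shift of the C2 aryl group to C3 or loss of HX to the unsaturated pyranopyranone: the two acetoxy groups make the aryl ring a poor migrating group and protect the catechol from the oxidant, whereas C4a is the donor-substituted carbon of a vinylogous ester fed by O1 and, through C7=C8, by O6.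

Step 5
Reactants: 8 methyl (2S,3S)-2-(3,4-diacetoxyphenyl)-6-methyl-4-oxo-2,3-dihydro-4H-furo[3,2-c]pyran-3-carboxylate
Product: 9 methyl (2S,3S)-2-(3,4-dihydroxyphenyl)-6-methyl-4-oxo-2,3-dihydro-4H-furo[3,2-c]pyran-3-carboxylate
Conditions: HCl (1.25 M in MeOH, 0.5 equiv), MeOH, 0 °C to rt
Reagents that add atoms: none
Why: Acid-catalysed transesterification of the aryl acetates to methyl acetate; the medium is non-basic, so C3–H is not removed, and exchange at the methyl ester is degenerate in methanol.

Step 6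
Reactants: 9 methyl (2S,3S)-2-(3,4-dihydroxyphenyl)-6-methyl-4-oxo-2,3-dihydro-4H-furo[3,2-c]pyran-3-carboxylate
Product: 10 methyl (2S,3S)-2-[3,4-bis(methoxymethoxy)phenyl]-6-methyl-4-oxo-2,3-dihydro-4H-furo[3,2-c]pyran-3-carboxylate
Conditions: MOMCl (3 equiv), iPr2NEt (4 equiv), CH2Cl2, 0 °C to rt
Reagents that add atoms: chloromethyl methyl ether, COCCl
Why: O-Alkylation of both phenols to base-stable acetals; the hindered amine is far too weak to enolise the C3 ester, and any reversible opening through the para-phenoxide leaves C3 fixed and should re-close to the trans isomer.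

Step 7
Reactants: 10 methyl (2S,3S)-2-[3,4-bis(methoxymethoxy)phenyl]-6-methyl-4-oxo-2,3-dihydro-4H-furo[3,2-c]pyran-3-carboxylate
Product: 11 (2S,3S)-2-[3,4-bis(methoxymethoxy)phenyl]-6-methyl-4-oxo-2,3-dihydro-4H-furo[3,2-c]pyran-3-carboxylic acid
Conditions: Me3SnOH (4 equiv), 1,2-dichloroethane, 80 °C; then cold 0.5 M HCl
Reagents that add atoms: trimethyltin hydroxide, C[Sn](C)(C)O
Why: Trimethyltin hydroxide cleaves the methyl ester under essentially neutral conditions, avoiding the C3 ester enolate whose β-elimination of O1 would destroy both stereocentres; the 2-pyranone lactone, a vinylogous carbonate, should not be attacked.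

Step 8
Reactants: 12 4-hydroxybenzaldehyde
Product: 13 4-(methoxymethoxy)benzaldehyde
Conditions: MOMCl (1.3 equiv), iPr2NEt (1.6 equiv), CH2Cl2, 0 °C to rt
Reagents that add atoms: chloromethyl methyl ether, COCCl
Why: Phenol O-alkylation; the acetal keeps the phenol masked through the basic condensation and the later acylation.

Step 9
Reactants: 11 (2S,3S)-2-[3,4-bis(methoxymethoxy)phenyl]-6-methyl-4-oxo-2,3-dihydro-4H-furo[3,2-c]pyran-3-carboxylic acid; 13 4-(methoxymethoxy)benzaldehyde
Product: 14 (2S,3S)-2-[3,4-bis(methoxymethoxy)phenyl]-6-[(E)-2-[4-(methoxymethoxy)phenyl]ethenyl]-4-oxo-2,3-dihydro-4H-furo[3,2-c]pyran-3-carboxylic acid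
Conditions: Mg(OMe)2 (4 equiv), MeOH, reflux; then cold 1 M HCl to pH 3
Reagents that add atoms: none
Why: Magnesium methoxide-mediated vinylogous aldol condensation of a 4-alkoxy-6-methyl-2-pyranone with an aromatic aldehyde, the standard entry to 6-styryl-2-pyranones; as its magnesium carboxylate the substrate has a non-acidic C3–H, so only the 6-methyl group is deprotonated, and elimination from the aldolate gives the conjugated E alkene.

Step 10
Reactants: 15 methyl acetoacetate
Product: 16 methyl 3-(trimethylsilyloxy)but-2-enoate (E/Z mixture, both usable)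
Conditions: Me3SiCl (1.2 equiv), Et3N (1.3 equiv), hexane, rt
Reagents that add atoms: chlorotrimethylsilane, C[Si](C)(C)Cl
Why: Soft enolisation and O-silylation of the β-keto ester.

Step 11
Reactants: 16 methyl 3-(trimethylsilyloxy)but-2-enoate
Product: 17 1-methoxy-1,3-bis(trimethylsilyloxy)buta-1,3-diene
Conditions: LDA (1.1 equiv), THF, −78 °C; Me3SiCl (1.2 equiv), −78 to 0 °C; distillation
Reagents that add atoms: chlorotrimethylsilane, C[Si](C)(C)Cl
Why: γ-Deprotonation of the silyl enol ether and O-silylation of the dienolate give the bis-silyl dienol ether of methyl acetoacetate, a masked acetoacetate dianion.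

Step 12
Reactants: 14 (2S,3S)-2-[3,4-bis(methoxymethoxy)phenyl]-6-[(E)-2-[4-(methoxymethoxy)phenyl]ethenyl]-4-oxo-2,3-dihydro-4H-furo[3,2-c]pyran-3-carboxylic acid; 17 1-methoxy-1,3-bis(trimethylsilyloxy)buta-1,3-diene
Product: 19 methyl 5-[(2S,3S)-2-[3,4-bis(methoxymethoxy)phenyl]-6-[(E)-2-[4-(methoxymethoxy)phenyl]ethenyl]-4-oxo-2,3-dihydro-4H-furo[3,2-c]pyran-3-yl]-3,5-dioxopentanoate, via acid chloride 18 (not isolated)
Conditions: 1-chloro-N,N,2-trimethylprop-1-en-1-amine (1.3 equiv), CH2Cl2, 0 °C to rt; then 17 (2 equiv), −78 °C to rt; aq. NH4Cl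
Reagents that add atoms: none
Why: The α-chloroenamine converts the acid into its chloride without releasing HCl, and the bis-silyl dienol ether is then C-acylated at its terminal carbon, a known route to 3,5-dioxo esters; no base is present, so C3 is not enolised and keeps its configuration.

Step 13
Reactants: 19 methyl 5-[(2S,3S)-2-[3,4-bis(methoxymethoxy)phenyl]-6-[(E)-2-[4-(methoxymethoxy)phenyl]ethenyl]-4-oxo-2,3-dihydro-4H-furo[3,2-c]pyran-3-yl]-3,5-dioxopentanoate
Product: 20 6-[(2S,3S)-2-[3,4-bis(methoxymethoxy)phenyl]-6-[(E)-2-[4-(methoxymethoxy)phenyl]ethenyl]-4-oxo-2,3-dihydro-4H-furo[3,2-c]pyran-3-yl]-4-hydroxy-2H-pyran-2-one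
Conditions: DBU (2 equiv), toluene, rt; then cold 1 M HCl
Reagents that add atoms: none
Why: Base-mediated lactonisation of a 3,5-dioxo ester (6-exo-trig attack of the C5 enol oxygen on the ester, loss of methanol) gives the 4-hydroxy-2-pyranone; DBU removes a proton from the far more acidic methylene groups of the tricarbonyl chain, and the resulting anion shields C3–H.

Step 14
Reactants: 20 6-[(2S,3S)-2-[3,4-bis(methoxymethoxy)phenyl]-6-[(E)-2-[4-(methoxymethoxy)phenyl]ethenyl]-4-oxo-2,3-dihydro-4H-furo[3,2-c]pyran-3-yl]-4-hydroxy-2H-pyran-2-one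
Product: 21 4-hydroxy-6-[(2S,3S)-2-(3,4-dihydroxyphenyl)-6-[(E)-2-(4-hydroxyphenyl)ethenyl]-4-oxo-2,3-dihydro-4H-furo[3,2-c]pyran-3-yl]-2H-pyran-2-one
Conditions: 3 M aq. HCl, THF (degassed), 40 °C, argon
Reagents that add atoms: none
Why: Acid hydrolysis of the three aryl methoxymethyl acetals; the aqueous medium avoids acid-catalysed O-methylation of the 4-hydroxypyranone, no base touches C3–H, and exclusion of air protects the catechol.

**Compound list**

1 | 3,4-dihydroxybenzaldehyde | O=Cc1ccc(O)c(O)c1 | starting material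
2 | 3,4-diacetoxybenzaldehyde | O=Cc1ccc(OC(C)=O)c(OC(C)=O)c1 | intermediate
3 | dehydroacetic acid (3-acetyl-4-hydroxy-6-methyl-2H-pyran-2-one) | CC(=O)c1c(O)cc(C)oc1=O | starting material
4 | 3-[(2E)-3-(3,4-diacetoxyphenyl)prop-2-enoyl]-4-hydroxy-6-methyl-2H-pyran-2-one | Cc1cc(O)c(C(=O)/C=C/c2ccc(OC(C)=O)c(OC(C)=O)c2)c(=O)o1 | intermediate
5 | (S)-2-(3,4-diacetoxyphenyl)-7-methyl-2,3-dihydro-4H,5H-pyrano[3,2-c]pyran-4,5-dione | Cc1cc2c(c(=O)o1)C(=O)C[C@@H](c1ccc(OC(C)=O)c(OC(C)=O)c1)O2 | intermediate
6 | (S)-2-(3,4-diacetoxyphenyl)-4-methoxy-7-methyl-2H,5H-pyrano[3,2-c]pyran-5-one (methyl enol ether of 5) | Cc1cc2c(c(=O)o1)C(OC)=C[C@@H](c1ccc(OC(C)=O)c(OC(C)=O)c1)O2 | intermediate (not isolated)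
7 | 2,3-trans 3-[acetoxy(phenyl)-λ3-iodanyl]-2-(3,4-diacetoxyphenyl)-4,4-dimethoxy-7-methyl-3,4-dihydro-2H,5H-pyrano[3,2-c]pyran-5-one (iodine anti to the aryl group, C2 as in 5) | Cc1cc2c(c(=O)o1)C(OC)(OC)[C@H](I(OC(C)=O)c1ccccc1)[C@@H](c1ccc(OC(C)=O)c(OC(C)=O)c1)O2 | intermediate (not isolated)
8 | methyl (2S,3S)-2-(3,4-diacetoxyphenyl)-6-methyl-4-oxo-2,3-dihydro-4H-furo[3,2-c]pyran-3-carboxylate (trans) | COC(=O)[C@H]1c2c(cc(C)oc2=O)O[C@@H]1c1ccc(OC(C)=O)c(OC(C)=O)c1 | intermediate
9 | methyl (2S,3S)-2-(3,4-dihydroxyphenyl)-6-methyl-4-oxo-2,3-dihydro-4H-furo[3,2-c]pyran-3-carboxylate | COC(=O)[C@H]1c2c(cc(C)oc2=O)O[C@@H]1c1ccc(O)c(O)c1 | intermediate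
10 | methyl (2S,3S)-2-[3,4-bis(methoxymethoxy)phenyl]-6-methyl-4-oxo-2,3-dihydro-4H-furo[3,2-c]pyran-3-carboxylate | COC(=O)[C@H]1c2c(cc(C)oc2=O)O[C@@H]1c1ccc(OCOC)c(OCOC)c1 | intermediate
11 | (2S,3S)-2-[3,4-bis(methoxymethoxy)phenyl]-6-methyl-4-oxo-2,3-dihydro-4H-furo[3,2-c]pyran-3-carboxylic acid | OC(=O)[C@H]1c2c(cc(C)oc2=O)O[C@@H]1c1ccc(OCOC)c(OCOC)c1 | intermediate
12 | 4-hydroxybenzaldehyde | O=Cc1ccc(O)cc1 | starting material
13 | 4-(methoxymethoxy)benzaldehyde | O=Cc1ccc(OCOC)cc1 | intermediate
14 | (2S,3S)-2-[3,4-bis(methoxymethoxy)phenyl]-6-[(E)-2-[4-(methoxymethoxy)phenyl]ethenyl]-4-oxo-2,3-dihydro-4H-furo[3,2-c]pyran-3-carboxylic acid | OC(=O)[C@H]1c2c(cc(/C=C/c3ccc(OCOC)cc3)oc2=O)O[C@@H]1c1ccc(OCOC)c(OCOC)c1 | intermediate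
15 | methyl acetoacetate | COC(=O)CC(C)=O | starting material
16 | methyl 3-(trimethylsilyloxy)but-2-enoate (E/Z mixture) | COC(=O)C=C(C)O[Si](C)(C)C | intermediate
17 | 1-methoxy-1,3-bis(trimethylsilyloxy)buta-1,3-diene | COC(=CC(=C)O[Si](C)(C)C)O[Si](C)(C)C | intermediate
18 | (2S,3S)-2-[3,4-bis(methoxymethoxy)phenyl]-6-[(E)-2-[4-(methoxymethoxy)phenyl]ethenyl]-4-oxo-2,3-dihydro-4H-furo[3,2-c]pyran-3-carbonyl chloride | O=C(Cl)[C@H]1c2c(cc(/C=C/c3ccc(OCOC)cc3)oc2=O)O[C@@H]1c1ccc(OCOC)c(OCOC)c1 | intermediate (not isolated)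
19 | methyl 5-[(2S,3S)-2-[3,4-bis(methoxymethoxy)phenyl]-6-[(E)-2-[4-(methoxymethoxy)phenyl]ethenyl]-4-oxo-2,3-dihydro-4H-furo[3,2-c]pyran-3-yl]-3,5-dioxopentanoate | COC(=O)CC(=O)CC(=O)[C@H]1c2c(cc(/C=C/c3ccc(OCOC)cc3)oc2=O)O[C@@H]1c1ccc(OCOC)c(OCOC)c1 | intermediate
20 | 6-[(2S,3S)-2-[3,4-bis(methoxymethoxy)phenyl]-6-[(E)-2-[4-(methoxymethoxy)phenyl]ethenyl]-4-oxo-2,3-dihydro-4H-furo[3,2-c]pyran-3-yl]-4-hydroxy-2H-pyran-2-one | O=c1cc(O)cc([C@H]2c3c(cc(/C=C/c4ccc(OCOC)cc4)oc3=O)O[C@@H]2c2ccc(OCOC)c(OCOC)c2)o1 | intermediate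
21 | 4-hydroxy-6-[(2S,3S)-2-(3,4-dihydroxyphenyl)-6-[(E)-2-(4-hydroxyphenyl)ethenyl]-4-oxo-2,3-dihydro-4H-furo[3,2-c]pyran-3-yl]-2H-pyran-2-one (CNP0330607.1) | O=c1cc(O)cc([C@H]2c3c(cc(/C=C/c4ccc(O)cc4)oc3=O)O[C@@H]2c2ccc(O)c(O)c2)o1 | target

**Step count**

Total: 14 steps. Longest linear sequence: 11 steps (1, 2, 3, 4, 5, 6, 7, 9, 12, 13, 14); steps 8, 10 and 11 make the two side components.

**Steps most likely to fail**

Step 4. The 1,2-shift may take another course: the C2 aryl group may migrate to C3, or the iodane may lose HX to give the fully unsaturated pyranopyranone. Acid methanolysis may also strip the acetates, after which the free catechol would be oxidised. Fallback, setting out from 2 and coming back at 8: Wittig olefination of 2 with methyl (triphenylphosphoranylidene)acetate in toluene at 80 °C should give methyl (E)-3-(3,4-diacetoxyphenyl)prop-2-enoate F1. Oxidative radical [3+2] annulation of F1 with commercial 4-hydroxy-6-methyl-2H-pyran-2-one (Cc1cc(O)cc(=O)o1), mediated by Mn(OAc)3·2H2O (trivalent manganese, 2.2 equiv) in AcOH at 70 °C, is a known way to make trans 2-aryl-dihydrofuran-3-carboxylates from cyclic 1,3-dicarbonyl compounds and cinnamates: the pyranone C3 radical adds to the ester-bearing alkene carbon, and the benzylic radical is oxidised and trapped by the enol oxygen. It should give the racemic trans ester F2, which is resolved by preparative chromatography on a chiral stationary phase to 8.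

Step 3. Facial selectivity may be poor, closure may stop at an equilibrium mixture with 4, or the ee may erode through base-mediated retro-oxa-Michael opening of 5 during the reaction or work-up. Fallback, setting out from 4 and coming back at 8: closure of 4 with Et3N in EtOH at rt should give the racemic pyranopyrandione F3. The conditions of step 4 should convert F3 into the racemic trans ester F4, which cannot racemise without a strong base, and F4 is resolved by preparative chromatography on a chiral stationary phase to 8.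

Step 9. Deprotonation of the 6-methyl group in the carboxylate may be slow, and long heating with alkoxide may open the dihydrofuran, by decarboxylative loss of O1 from C2 or by addition–elimination at C7a. Fallback, setting out from 11 (with 13) and coming back at 14: the one-pot thermodynamic condensation is replaced by a kinetic aldol addition and a separate acid dehydration. Treatment of 11 with LiN(SiMe3)2 (2.2 equiv) in THF at −78 °C should form the carboxylate/6-methylene dianion, which adds to 13 to give, after a cold HCl quench, the aldol adduct F5 as a mixture of carbinol epimers. Dehydration of F5 with catalytic p-TsOH in CH2Cl2 at rt (E1 through the para-alkoxybenzyl cation) should give 14.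

**Further compounds**

F1 | step 4 | methyl (E)-3-(3,4-diacetoxyphenyl)prop-2-enoate | COC(=O)/C=C/c1ccc(OC(C)=O)c(OC(C)=O)c1
F2 | step 4 | racemic trans methyl 2-(3,4-diacetoxyphenyl)-6-methyl-4-oxo-2,3-dihydro-4H-furo[3,2-c]pyran-3-carboxylate (both enantiomers) | COC(=O)[C@H]1c2c(cc(C)oc2=O)O[C@@H]1c1ccc(OC(C)=O)c(OC(C)=O)c1.COC(=O)[C@@H]1c2c(cc(C)oc2=O)O[C@H]1c1ccc(OC(C)=O)c(OC(C)=O)c1
F3 | step 3 | racemic 2-(3,4-diacetoxyphenyl)-7-methyl-2,3-dihydro-4H,5H-pyrano[3,2-c]pyran-4,5-dione | Cc1cc2c(c(=O)o1)C(=O)CC(c1ccc(OC(C)=O)c(OC(C)=O)c1)O2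
F4 | step 3 | racemic trans methyl 2-(3,4-diacetoxyphenyl)-6-methyl-4-oxo-2,3-dihydro-4H-furo[3,2-c]pyran-3-carboxylate (both enantiomers) | COC(=O)[C@H]1c2c(cc(C)oc2=O)O[C@@H]1c1ccc(OC(C)=O)c(OC(C)=O)c1.COC(=O)[C@@H]1c2c(cc(C)oc2=O)O[C@H]1c1ccc(OC(C)=O)c(OC(C)=O)c1
F5 | step 9 | (2S,3S)-2-[3,4-bis(methoxymethoxy)phenyl]-6-[2-hydroxy-2-[4-(methoxymethoxy)phenyl]ethyl]-4-oxo-2,3-dihydro-4H-furo[3,2-c]pyran-3-carboxylic acid (carbinol epimers) | OC(=O)[C@H]1c2c(cc(CC(O)c3ccc(OCOC)cc3)oc2=O)O[C@@H]1c1ccc(OCOC)c(OCOC)c1
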